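## Structural features

The target is a flavan. Aromatic ring A (C4a, C5–C8, C8a, free OH on C7) is fused to the saturated pyran ring C (O1, C2, C3, C4), and C2 carries aromatic ring B (C1'–C6').

Ring B is pentasubstituted in one unbroken run: C1' (bond to C2), C2' (prenyl), C3' (free OH), C4' (ring oxygen of ring D) and C5' (vinyl carbon of ring D). Only C6' bears hydrogen, and ring D is a 2,2-dimethyl-2H-pyran fused on C4'–C5'.

C2 is the only stereocentre, (R). It has no neighbouring stereocentre to relay from, so its configuration must come from a catalyst or reagent.

C2 is a secondary benzylic aryl ether, shielded on one side by the C2' prenyl group, and its cation is stabilised by the para oxygen on C4'. Displacement at C2 is therefore slow and ionisation easy, which threatens every SN2-type closure of ring C and every later acidic step.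

The fragile groups are the prenyl olefin next to the free 3'-OH (acid closes a chroman), the styrene-type olefin of ring D (acid, hydrogenation, electrophilic oxidants) and the two phenols. Hydrogenation, ionic reduction and strong acid are thus excluded once ring B is complete, which disables the usual redox corrections at C3 and C4 of flavanones and flavenes.

The real difficulty is to set C2 next to a complete, crowded B/D unit, and then to finish ring C without acid and without reduction that touches the other olefins.

The key step exploits the easy ionisation at C2. If C3–C4 is written as an ethynyl group, C2 becomes the γ-carbon of a copper allenylidene conjugated with ring B. This centre is planar, both enantiomers of a racemic ester collapse into it, and O1 of ring A is added to it under control of a chiral ligand.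

A second helpful feature is that O3' and O4' each have a single free ortho carbon (C2' and C5'). Sigmatropic shifts from oxygen to carbon can therefore only deliver the prenyl group and ring D to the right places.

## Logic of the disconnections

**16 from 15.** No skeletal bond is cut. The free phenols on C7 and C3' are traced back to two silyl ethers (forward: cleavage of O7–Si and O3'–Si). Fluoride is the one deprotection that leaves the prenyl group, ring D and the C2–O1 bond alone. The gain is that both phenols stay masked through all organometallic steps. The demand is a buffered, acid-free desilylation.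

**15 from 13 by way of 14.** The cut is C4–C4a, the sp3–sp2 bond of ring C that lies farthest from C2. Closing ring C here touches neither C2–O1 nor C2–H and needs neither acid nor hydrogenation: C4 arrives as a primary alkylborane and C4a as an aryl bromide. Ring C is simplified to an open aryl ether. The forward step must hydroborate only the monosubstituted C3=C4 olefin in the presence of the prenyl and ring D olefins, and the coupling must outrun β-hydride elimination.

**13 from 12.** No skeletal bond is cut: C3=C4 is traced back to C3≡C4. The alkyne is what makes the key step possible. The demand is a semi-hydrogenation that stops at the alkene and spares C4a–Br, C2–O1 and the other olefins.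

**12 from 8 and 10 (key disconnection).** The cut is O1–C2, made between two separate molecules and not as a ring closure. In one sentence: enantioconvergent copper-allenylidene O-propargylation of 10 by racemic 8.

- The cut is placed here because C2 is the carbon that ionises most easily. The forward step uses that ionisation inside a chiral catalyst instead of fighting it.
- The gain is the largest of the route. The molecule falls into a ring A piece of six carbons and a complete B/D piece, and the only stereocentre is removed, since 8 may be racemic.
- The demands are attack through O1 and not through a ring carbon of 10, attack at the γ-carbon, one face only, and no interference from the C2' prenyl group.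

**8 from 6.** The cut is C2–C3 (together with the acyl–O bond). The unit C3–C4 is added as an ethynyl nucleophile to the formyl carbon, which becomes C2. No stereocontrol is needed because the key step erases this centre. The precursor is a plain aromatic aldehyde. The demand is trapping of the alkoxide in the same flask so that the labile ester is handled only once.

**6 from 5 and 5 from 4.** After removal of the O3'–Si bond, the cut is C2'–CH2 of the prenyl group. A retro-aromatic Claisen step returns the five-carbon unit to O3' as a tertiary allyl ether. C2' is the only free ortho carbon of O3', and the [3,3] shift inverts the allyl unit, so the tertiary ether gives the linear prenyl group. The contiguous pattern C1'–C4' arises without any directing group. The demand is that the shift is faster than fragmentation of the tertiary ether.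

**4 from 3.** The cut is O3'–C(tertiary). The forward step is a π-allylpalladium etherification that must attack the more substituted allyl terminus.

**3 from 2.** The cut is C5'–C(vinyl) of ring D, with formal reopening of ring D. The retron is that of the propargyl Claisen/electrocyclisation cascade, and C5' is the only free ortho carbon of O4'. The two sigmatropic events are kept apart on purpose. A catechol carrying both unsaturated tertiary ethers at once could escape through an ipso-Claisen shift followed by an intramolecular Diels–Alder reaction.

**2 from 1.** The cut is O4'–C(tertiary). The para formyl group makes the 4'-OH the more acidic of the two, so O3' and O4' are told apart without protecting groups. The demand is one equivalent of base.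

**10 from 9.** The cut is O7–Si. The OH para to bromine is the less hindered one. The demand is a bulky silyl chloride used in one equivalent.

## Other disconnections considered

**Alternative 1:** the first plan that comes to mind cuts C2–C3 and O1–C2.

- Forward: Claisen–Schmidt condensation of the ring A acetophenone A1 with aldehyde 6 would give the 2'-hydroxychalcone A2. An enantioselective intramolecular oxa-Michael addition would close ring C to the flavanone A3, and the C4 carbonyl group would then be taken down to CH2.
- Stereochemical ground: in A3, C2 lies β to a ketone, so retro-oxa-Michael opening is available under base or acid, and the stereocentre stays labile as long as the carbonyl group is present.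
- Structural ground: the C2' prenyl group twists ring B out of conjugation and disfavours the closed form.
- Compatibility ground: removal of C4=O needs hydride followed by ionic or hydrogenolytic deoxygenation, the very conditions that ring D and the prenyl/3'-O pair cannot survive.
- Step economy: three redox operations would follow the stereocentre. The chosen plan never raises C3 or C4 above the hydrocarbon level that can be corrected selectively.

**Alternative 2:** cut C2–C1'.

- Forward: the racemic chromene acetal A4 would be ionised to an achiral 1-benzopyrylium ion. An aryl boronate would be added enantioselectively under a chiral diol/Lewis acid system to give a 2-aryl-2H-chromene, which is also a stereoconvergent step of known type.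
- First ground: the complete ring B cannot be used. The C2' prenyl group sits ortho to boron, and the C3=C4 olefin that remains cannot be hydrogenated selectively beside the very similar olefin of ring D.
- Consequence: a plain boronate such as A5 would have to be used, giving A6, and prenyl group and ring D would have to be built afterwards.
- Second ground: O3' and O4' would then lack the para formyl handle and would need extra, mutually orthogonal protecting groups.
- Third ground: a flavan with a free 4'-OH para to C2 would meet base and could open ring C through a para-quinone methide. The plan is longer by about three steps and exposes C2 more.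

**Alternative 3:** cut O1–C2 and C3–C4 together.

- Forward: an inverse-demand hetero-Diels–Alder reaction of the styrene A7 with the ortho-quinone methide A8, generated in the flask under a chiral Brønsted acid, would give 15 in one step and would be the shortest plan.
- Mechanistic ground: with so electron-rich a styrene the addition should be stepwise. C3–C4 forms first, and C2 is then set by collapse of a freely rotating para-alkoxybenzyl cation, where the chiral anion has little grip.
- Catalyst ground: A8 carries no substituent on its methide carbon to orient it in the catalyst pocket.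
- Chemoselectivity ground: the prenyl and ring D olefins are competing nucleophiles.
- Product stability ground: the acid that forms 15 can re-ionise its C2–O1 bond and racemise it.

Key step: step 8

Assumption: the pybox antipode that leads to (R)-12 is assigned by analogy with simpler 1-arylpropargyl esters and would be confirmed on 16; both antipodes and the five-carbon reagents of steps 1 and 3 are taken as purchasable.

## Steps

Step 1
Reactants: 1 3,4-dihydroxybenzaldehyde
Product: 2 3-hydroxy-4-[(2-methylbut-3-yn-2-yl)oxy]benzaldehyde
Conditions: 3-chloro-3-methylbut-1-yne (1.2 equiv), K2CO3 (1.05 equiv), KI (cat.), DMF, 55 °C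
Reagents that add atoms: 3-chloro-3-methylbut-1-yne, C#CC(C)(C)Cl
Why: Site-selective Williamson-type O-alkylation: with one equivalent of base only the 4-OH, acidified by the para formyl group, is ionised, so the tertiary propargylic electrophile is taken up at O4 and the 3-OH stays free; monoalkylation of this catechol aldehyde at O4 is a familiar selectivity.

Step 2
Reactants: 2 3-hydroxy-4-[(2-methylbut-3-yn-2-yl)oxy]benzaldehyde
Product: 3 8-hydroxy-2,2-dimethyl-2H-chromene-6-carbaldehyde
Conditions: PhNEt2, 180 °C, Ar
Reagents that add atoms: none
Why: Aromatic propargyl Claisen rearrangement to the only ortho carbon that bears hydrogen, then enolisation, 1,5-hydrogen shift and oxa-6π electrocyclisation, the standard thermal route from aryl 1,1-dimethylpropargyl ethers to 2,2-dimethyl-2H-chromenes; ring D is closed and no stereocentre is formed.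

Step 3
Reactants: 3 8-hydroxy-2,2-dimethyl-2H-chromene-6-carbaldehyde
Product: 4 2,2-dimethyl-8-[(2-methylbut-3-en-2-yl)oxy]-2H-chromene-6-carbaldehyde
Conditions: tert-butyl 2-methylbut-3-en-2-yl carbonate (1.5 equiv), Pd(PPh3)4 (2 mol %), THF, 0 °C
Reagents that add atoms: tert-butyl 2-methylbut-3-en-2-yl carbonate, C=CC(C)(C)OC(=O)OC(C)(C)C
Why: Decarboxylative Tsuji–Trost O-allylation: zerovalent palladium ionises the tertiary carbonate, the tert-butoxide set free deprotonates the phenol, and the phenoxide attacks the more substituted terminus of the 1,1-dimethylallyl complex under kinetic control at low temperature, the usual way to reverse-prenyl aryl ethers.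

Step 4
Reactants: 4 2,2-dimethyl-8-[(2-methylbut-3-en-2-yl)oxy]-2H-chromene-6-carbaldehyde
Product: 5 8-hydroxy-2,2-dimethyl-7-(3-methylbut-2-en-1-yl)-2H-chromene-6-carbaldehyde
Conditions: PhNEt2, 130 °C, Ar
Reagents that add atoms: none
Why: Aromatic Claisen rearrangement: of the two ortho carbons one is the ring fusion carbon bearing the ring D oxygen, so only the shift to C7 (C2' of the target) can end in rearomatisation, and the [3,3] inversion turns the tertiary allyl ether into the linear prenyl group; the weakly basic solvent suppresses acid-induced cleavage of the ether.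

Step 5
Reactants: 5 8-hydroxy-2,2-dimethyl-7-(3-methylbut-2-en-1-yl)-2H-chromene-6-carbaldehyde
Product: 6 8-[(tert-butyldimethylsilyl)oxy]-2,2-dimethyl-7-(3-methylbut-2-en-1-yl)-2H-chromene-6-carbaldehyde
Conditions: TBSCl, imidazole, DMAP (cat.), DMF, 40 °C
Reagents that add atoms: tert-butyldimethylsilyl chloride, CC(C)(C)[Si](C)(C)Cl
Why: Standard silylation of a phenol; the flanked position makes the silyl ether robust towards the Grignard reagent, the amine base and the aqueous phosphate of later steps, and prevents this phenol from competing as a nucleophile in step 8.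

Step 6
Reactants: 6 8-[(tert-butyldimethylsilyl)oxy]-2,2-dimethyl-7-(3-methylbut-2-en-1-yl)-2H-chromene-6-carbaldehyde
Product: 8 rac-1-{8-[(tert-butyldimethylsilyl)oxy]-2,2-dimethyl-7-(3-methylbut-2-en-1-yl)-2H-chromen-6-yl}prop-2-yn-1-yl acetate, via bromomagnesium alkoxide 7 (not isolated)
Conditions: HC≡CMgBr (1.3 equiv), THF, −20 to 0 °C; then Ac2O (2 equiv), 0 °C to rt
Reagents that add atoms: ethynylmagnesium bromide, C#C[Mg]Br; acetic anhydride, CC(=O)OC(C)=O
Why: Grignard 1,2-addition to the aldehyde and acylation of the alkoxide in the same flask; the new centre (the future C2) is formed racemic on purpose because step 8 erases it, and the one-flask trapping avoids isolation of the ionisable electron-rich carbinol.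

Step 7
Reactants: 9 4-bromobenzene-1,3-diol
Product: 10 2-bromo-5-[(triisopropylsilyl)oxy]phenol
Conditions: TIPSCl (1.0 equiv), imidazole, CH2Cl2/DMF, −10 to 0 °C
Reagents that add atoms: triisopropylsilyl chloride, CC(C)[Si](Cl)(C(C)C)C(C)C
Why: Sterically governed monosilylation: the very bulky silyl chloride takes the OH para to bromine, while the OH ortho to bromine is hindered and engaged in a hydrogen bond to the halogen; this leaves free exactly the oxygen that becomes O1.

Step 8
Reactants: 8 rac-1-{8-[(tert-butyldimethylsilyl)oxy]-2,2-dimethyl-7-(3-methylbut-2-en-1-yl)-2H-chromen-6-yl}prop-2-yn-1-yl acetate; 10 2-bromo-5-[(triisopropylsilyl)oxy]phenol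
Product: 12 (R)-6-{1-[2-bromo-5-(triisopropylsilyloxy)phenoxy]prop-2-yn-1-yl}-8-(tert-butyldimethylsilyloxy)-2,2-dimethyl-7-(3-methylbut-2-en-1-yl)-2H-chromene, via copper allenylidene 11 (not isolated)
Conditions: CuOTf·0.5C6H6 (5 mol %), 2,6-bis(4,5-diphenyl-4,5-dihydrooxazol-2-yl)pyridine (diPh-pybox, one antipode, 10 mol %), iPr2NEt (1.2 equiv), 10 (1.5 equiv), ClCH2CH2Cl, −10 °C
Reagents that add atoms: none
Why: Monovalent copper bound to the pybox ligand and iPr2NEt convert the terminal alkyne of either enantiomer of 8 into a copper acetylide, which expels acetate with help from the para oxygen on C4' to give the copper allenylidene 11; its C2 is trigonal and planar, so the configuration of 8 is erased and both enantiomers enter one channel. The phenoxide of 10 adds through O1 to C2, the γ-carbon of 11, and protonolysis of the resulting copper acetylide releases 12 and the catalyst. The closest known reaction type is the copper–pybox-catalysed enantioselective propargylic etherification of racemic 1-arylprop-2-ynyl esters by phenols. No ring is closed: the step forms the O1–C2 bond that joins ring A to the B/D half and leaves C3≡C4 and C4a–Br in place for the closure of ring C. The one new stereocentre, C2, is controlled by the ligand alone: its phenyl groups lie edge-to-face against ring B of 11 and screen one face, and the antipode is chosen so that O1 enters on the face that gives (R). O- over C-attack is needed and is secured by the bromine of 10, which acidifies the OH group and deactivates the ring, and by the TIPS group beside the two remaining nucleophilic ring carbons; γ- over α-attack is inherent in the allenylidene. Because the bond is made at a trigonal carbon three bonds away from the metal, the C2' prenyl group that would block an SN2 displacement is tolerated, and an excess of 10 lets the phenoxide outrun capture of 11 by that olefin. Low temperature and the modest leaving group keep uncatalysed ionisation of 8 and re-ionisation of 12 slow.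

Step 9
Reactants: 12 (R)-6-{1-[2-bromo-5-(triisopropylsilyloxy)phenoxy]prop-2-yn-1-yl}-8-(tert-butyldimethylsilyloxy)-2,2-dimethyl-7-(3-methylbut-2-en-1-yl)-2H-chromene
Product: 13 (R)-6-{1-[2-bromo-5-(triisopropylsilyloxy)phenoxy]prop-2-en-1-yl}-8-(tert-butyldimethylsilyloxy)-2,2-dimethyl-7-(3-methylbut-2-en-1-yl)-2H-chromene
Conditions: H2 (1 atm), Pd/CaCO3 poisoned with Pb(OAc)2 (Lindlar catalyst), quinoline, EtOAc, rt
Reagents that add atoms: none
Why: Lindlar semi-hydrogenation: the terminal alkyne binds to the poisoned palladium far more strongly than any alkene, so the prenyl and ring D olefins, the aryl bromide and the C2–O1 bond should be left alone; C2 is not involved and keeps its configuration.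

Step 10
Reactants: 13 (R)-6-{1-[2-bromo-5-(triisopropylsilyloxy)phenoxy]prop-2-en-1-yl}-8-(tert-butyldimethylsilyloxy)-2,2-dimethyl-7-(3-methylbut-2-en-1-yl)-2H-chromene
Product: 15 (2R)-2-[8-(tert-butyldimethylsilyloxy)-2,2-dimethyl-7-(3-methylbut-2-en-1-yl)-2H-chromen-6-yl]-7-(triisopropylsilyloxy)chromane, via B-alkyl-9-BBN borane 14 (not isolated)
Conditions: 9-BBN-H dimer (1.3 equiv B–H), THF, 0 °C to rt; then Pd(OAc)2 (5 mol %), SPhos (10 mol %), K3PO4 (3 M aq), THF/DMF, 60 °C, dilute
Reagents that add atoms: 9-borabicyclo[3.3.1]nonane (9-BBN-H), B1C2CCCC1CCC2 (its boron and carbon atoms stay in 14 only; 15 keeps one hydrogen)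
Why: 9-BBN-H hydroborates only the monosubstituted C3=C4 olefin, placing boron on C4, and ignores the trisubstituted prenyl and the hindered cis-disubstituted ring D olefins; boron stands 1,3 to O1, so no β-alkoxy elimination is possible. The intramolecular B-alkyl Suzuki–Miyaura coupling then closes the six-membered ring C at C4–C4a by reductive elimination from a seven-membered palladacycle. The medium is basic and non-reducing, so C2 is untouched.

Step 11
Reactants: 15 (2R)-2-[8-(tert-butyldimethylsilyloxy)-2,2-dimethyl-7-(3-methylbut-2-en-1-yl)-2H-chromen-6-yl]-7-(triisopropylsilyloxy)chromane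
Product: 16 (2R)-2-[8-hydroxy-2,2-dimethyl-7-(3-methylbut-2-en-1-yl)-2H-chromen-6-yl]chroman-7-ol (target)
Conditions: Bu4NF (2.5 equiv), AcOH (2.5 equiv), THF, 0 °C
Reagents that add atoms: none
Why: Fluoride cleavage of both phenolic silyl ethers; the acetic acid buffer keeps the medium near neutral, so neither acid-induced chroman formation from the prenyl phenol nor base-induced chemistry of the phenoxides should occur, and O4' is alkylated, so no quinone methide path to racemisation exists.

## Compound list

1 | 3,4-dihydroxybenzaldehyde | O=Cc1ccc(O)c(O)c1 | starting material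
2 | 3-hydroxy-4-[(2-methylbut-3-yn-2-yl)oxy]benzaldehyde | C#CC(C)(C)Oc1ccc(C=O)cc1O | intermediate
3 | 8-hydroxy-2,2-dimethyl-2H-chromene-6-carbaldehyde | CC1(C)C=Cc2cc(C=O)cc(O)c2O1 | intermediate
4 | 2,2-dimethyl-8-[(2-methylbut-3-en-2-yl)oxy]-2H-chromene-6-carbaldehyde | C=CC(C)(C)Oc1cc(C=O)cc2c1OC(C)(C)C=C2 | intermediate
5 | 8-hydroxy-2,2-dimethyl-7-(3-methylbut-2-en-1-yl)-2H-chromene-6-carbaldehyde | CC(C)=CCc1c(C=O)cc2c(c1O)OC(C)(C)C=C2 | intermediate
6 | 8-[(tert-butyldimethylsilyl)oxy]-2,2-dimethyl-7-(3-methylbut-2-en-1-yl)-2H-chromene-6-carbaldehyde | CC(C)=CCc1c(C=O)cc2c(c1O[Si](C)(C)C(C)(C)C)OC(C)(C)C=C2 | intermediate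
7 | bromomagnesium alkoxide of the racemic ethynyl carbinol derived from 6 | CC(C)=CCc1c(C(O[Mg]Br)C#C)cc2c(c1O[Si](C)(C)C(C)(C)C)OC(C)(C)C=C2 | intermediate
8 | rac-1-{8-[(tert-butyldimethylsilyl)oxy]-2,2-dimethyl-7-(3-methylbut-2-en-1-yl)-2H-chromen-6-yl}prop-2-yn-1-yl acetate | CC(C)=CCc1c(C(OC(C)=O)C#C)cc2c(c1O[Si](C)(C)C(C)(C)C)OC(C)(C)C=C2 | intermediate
9 | 4-bromobenzene-1,3-diol | Oc1ccc(Br)c(O)c1 | starting material
10 | 2-bromo-5-[(triisopropylsilyl)oxy]phenol | Oc1cc(O[Si](C(C)C)(C(C)C)C(C)C)ccc1Br | intermediate
11 | copper allenylidene of the B/D unit (pybox ligand omitted; drawn as the copper acetylide/propargyl cation resonance form) | CC(C)=CCc1c([CH+]C#C[Cu])cc2c(c1O[Si](C)(C)C(C)(C)C)OC(C)(C)C=C2 | intermediate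
12 | (R)-6-{1-[2-bromo-5-(triisopropylsilyloxy)phenoxy]prop-2-yn-1-yl}-8-(tert-butyldimethylsilyloxy)-2,2-dimethyl-7-(3-methylbut-2-en-1-yl)-2H-chromene | CC(C)=CCc1c([C@H](Oc2cc(O[Si](C(C)C)(C(C)C)C(C)C)ccc2Br)C#C)cc2c(c1O[Si](C)(C)C(C)(C)C)OC(C)(C)C=C2 | intermediate
13 | (R)-6-{1-[2-bromo-5-(triisopropylsilyloxy)phenoxy]prop-2-en-1-yl}-8-(tert-butyldimethylsilyloxy)-2,2-dimethyl-7-(3-methylbut-2-en-1-yl)-2H-chromene | CC(C)=CCc1c([C@H](Oc2cc(O[Si](C(C)C)(C(C)C)C(C)C)ccc2Br)C=C)cc2c(c1O[Si](C)(C)C(C)(C)C)OC(C)(C)C=C2 | intermediate
14 | (R)-B-alkyl-9-BBN borane from 13 (boron on C4) | CC(C)=CCc1c([C@H](Oc2cc(O[Si](C(C)C)(C(C)C)C(C)C)ccc2Br)CCB2C3CCCC2CCC3)cc2c(c1O[Si](C)(C)C(C)(C)C)OC(C)(C)C=C2 | intermediate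
15 | (2R)-2-[8-(tert-butyldimethylsilyloxy)-2,2-dimethyl-7-(3-methylbut-2-en-1-yl)-2H-chromen-6-yl]-7-(triisopropylsilyloxy)chromane | CC(C)=CCc1c([C@H]2CCc3ccc(O[Si](C(C)C)(C(C)C)C(C)C)cc3O2)cc2c(c1O[Si](C)(C)C(C)(C)C)OC(C)(C)C=C2 | intermediate
16 | (2R)-2-[8-hydroxy-2,2-dimethyl-7-(3-methylbut-2-en-1-yl)-2H-chromen-6-yl]chroman-7-ol | CC(C)=CCc1c([C@H]2CCc3ccc(O)cc3O2)cc2c(c1O)OC(C)(C)C=C2 | target

## Step count and least certain steps

Total step count: 11. Longest linear sequence: 10 steps (steps 1–6 and 8–11); step 7 is the one-step branch.

**Step 8 (key step).**

- The most likely failure is loss of enantiopurity by ionisation outside the chiral pocket. Ring B is so electron-rich that 8 may ionise without copper, and the 2-bromophenoxide of 12 is a fair leaving group, so 12 may re-enter the allenylidene manifold on long exposure.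
- The second risk is interception of the allenylidene by the neighbouring prenyl olefin (an ene-type five-membered ring closure).
- The third risk is C-propargylation of the resorcinol-type ring of 10.
- The fallback sets out from 6 and comes back at 12, and replaces the convergent ionisation by reagent-controlled addition plus inversion.
  - Catalytic asymmetric alkynylation of 6 with trimethylsilylacetylene (Et2Zn, Ti(OiPr)4, one antipode of BINOL) would give (R)-1-aryl-3-(trimethylsilyl)prop-2-yn-1-ol F1. This compound is (R) only because the silylalkynyl group outranks aryl; its spatial arrangement is opposite to that of 12.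
  - Mitsunobu etherification with 10 (PPh3, DIAD, toluene, −20 °C) would invert the centre to the silylated aryl propargyl ether F2.
  - Selective C-desilylation (AgNO3 cat., aqueous acetone), which leaves phenolic silyl ethers alone, would give 12.

**Step 10.**

- Oxidative addition into the electron-rich, ortho-alkoxy aryl bromide may be slow. The alkylborane would then be lost by protodeboronation, or the alkylpalladium species by β-hydride elimination; intermolecular coupling is a further drain.
- The fallback sets out from 13 (through 14) and comes back at 15, and closes the same bond by carbanion chemistry.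
  - Oxidation of 14 with NaBO3·4H2O would give the primary alcohol F3.
  - CBr4/PPh3 would give the primary bromide F4.
  - A Parham cyclisation would close ring C to 15. With n-BuLi in THF at −100 °C, bromine–lithium exchange is faster at the aryl than at the primary alkyl bromide, and warming then brings about the ring closure.

**Step 3.**

- The branched selectivity may erode. The palladium catalyst can re-ionise the tertiary ether and funnel it to the linear prenyl ether, and C-allylation of the phenoxide may intrude.
- The fallback sets out from 3 and comes back at 4, and builds the tertiary C–O bond by another mechanism. Copper-catalysed propargylation (3-chloro-3-methylbut-1-yne, DBU, CuCl2·2H2O cat., MeCN, 0 °C) would give 2,2-dimethyl-8-[(2-methylbut-3-yn-2-yl)oxy]-2H-chromene-6-carbaldehyde F5. Semi-hydrogenation over Pd/CaCO3 poisoned with Pb(OAc)2 would convert it into 4.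

**Step 4.**

- The tertiary allyl ether may fragment (loss of isoprene, return to 3) faster than it rearranges. The ortho relation of formyl and prenyl groups in the product also opens a thermal carbonyl-ene pathway on prolonged heating.
- The fallback sets out from 3 and comes back at 5, bypassing steps 3 and 4. It is a direct ortho-C-prenylation of the sodium phenoxide of 3 with 1-bromo-3-methylbut-2-ene in toluene. The tight ion pair in a non-polar medium directs alkylation to carbon, and C7 is the only free ortho carbon. This fallback makes no new compound (F0).

## Further compounds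

F1 | step 8 | (R)-1-{8-[(tert-butyldimethylsilyl)oxy]-2,2-dimethyl-7-(3-methylbut-2-en-1-yl)-2H-chromen-6-yl}-3-(trimethylsilyl)prop-2-yn-1-ol | CC(C)=CCc1c([C@@H](O)C#C[Si](C)(C)C)cc2c(c1O[Si](C)(C)C(C)(C)C)OC(C)(C)C=C2
F2 | step 8 | (S)-6-{1-[2-bromo-5-(triisopropylsilyloxy)phenoxy]-3-(trimethylsilyl)prop-2-yn-1-yl}-8-(tert-butyldimethylsilyloxy)-2,2-dimethyl-7-(3-methylbut-2-en-1-yl)-2H-chromene | CC(C)=CCc1c([C@H](Oc2cc(O[Si](C(C)C)(C(C)C)C(C)C)ccc2Br)C#C[Si](C)(C)C)cc2c(c1O[Si](C)(C)C(C)(C)C)OC(C)(C)C=C2
F3 | step 10 | (R)-3-[2-bromo-5-(triisopropylsilyloxy)phenoxy]-3-[8-(tert-butyldimethylsilyloxy)-2,2-dimethyl-7-(3-methylbut-2-en-1-yl)-2H-chromen-6-yl]propan-1-ol | CC(C)=CCc1c([C@H](Oc2cc(O[Si](C(C)C)(C(C)C)C(C)C)ccc2Br)CCO)cc2c(c1O[Si](C)(C)C(C)(C)C)OC(C)(C)C=C2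
F4 | step 10 | (R)-6-{3-bromo-1-[2-bromo-5-(triisopropylsilyloxy)phenoxy]propyl}-8-(tert-butyldimethylsilyloxy)-2,2-dimethyl-7-(3-methylbut-2-en-1-yl)-2H-chromene | CC(C)=CCc1c([C@H](Oc2cc(O[Si](C(C)C)(C(C)C)C(C)C)ccc2Br)CCBr)cc2c(c1O[Si](C)(C)C(C)(C)C)OC(C)(C)C=C2
F5 | step 3 | 2,2-dimethyl-8-[(2-methylbut-3-yn-2-yl)oxy]-2H-chromene-6-carbaldehyde | C#CC(C)(C)Oc1cc(C=O)cc2c1OC(C)(C)C=C2
F0 | step 4 | none | none
A1 | alternative 1 | 1-{2-hydroxy-4-[(triisopropylsilyl)oxy]phenyl}ethan-1-one | CC(=O)c1ccc(O[Si](C(C)C)(C(C)C)C(C)C)cc1O
A2 | alternative 1 | (E)-3-[8-(tert-butyldimethylsilyloxy)-2,2-dimethyl-7-(3-methylbut-2-en-1-yl)-2H-chromen-6-yl]-1-[2-hydroxy-4-(triisopropylsilyloxy)phenyl]prop-2-en-1-one | CC(C)=CCc1c(/C=C/C(=O)c3ccc(O[Si](C(C)C)(C(C)C)C(C)C)cc3O)cc2c(c1O[Si](C)(C)C(C)(C)C)OC(C)(C)C=C2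
A3 | alternative 1 | (2R)-2-[8-(tert-butyldimethylsilyloxy)-2,2-dimethyl-7-(3-methylbut-2-en-1-yl)-2H-chromen-6-yl]-7-(triisopropylsilyloxy)chroman-4-one | CC(C)=CCc1c([C@H]2CC(=O)c3ccc(O[Si](C(C)C)(C(C)C)C(C)C)cc3O2)cc2c(c1O[Si](C)(C)C(C)(C)C)OC(C)(C)C=C2
A4 | alternative 2 | rac-2-ethoxy-7-[(triisopropylsilyl)oxy]-2H-chromene | CCOC1C=Cc2ccc(O[Si](C(C)C)(C(C)C)C(C)C)cc2O1
A5 | alternative 2 | diethyl [4-(benzyloxy)-3-(methoxymethoxy)phenyl]boronate | CCOB(OCC)c1ccc(OCc2ccccc2)c(OCOC)c1
A6 | alternative 2 | (2R)-2-[4-(benzyloxy)-3-(methoxymethoxy)phenyl]-7-[(triisopropylsilyl)oxy]-2H-chromene | COCOc1cc([C@H]2C=Cc3ccc(O[Si](C(C)C)(C(C)C)C(C)C)cc3O2)ccc1OCc1ccccc1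
A7 | alternative 3 | 8-[(tert-butyldimethylsilyl)oxy]-6-ethenyl-2,2-dimethyl-7-(3-methylbut-2-en-1-yl)-2H-chromene | CC(C)=CCc1c(C=C)cc2c(c1O[Si](C)(C)C(C)(C)C)OC(C)(C)C=C2
A8 | alternative 3 | 6-methylidene-3-[(triisopropylsilyl)oxy]cyclohexa-2,4-dien-1-one | C=C1C=CC(O[Si](C(C)C)(C(C)C)C(C)C)=CC1=O
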